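**Analysis of the target**

Compound 19 (C26H36O4) is a 20-membered macrocycle. Two benzene rings are joined twice: by an unbranched chain of fourteen methylene groups (C1' on B6 to C14' on A5) and by a diaryl ether oxygen between A1 and B1. Ring A is 1,3,5-trisubstituted (ether O on A1, OH on A3, chain on A5) and is bridged meta. Ring B is 1,2,4,6-tetrasubstituted (ether O on B1, OH on B2 and B4, chain on B6) and is bridged ortho. There is no stereocentre, and a ring of this size with a flexible chain should show no stable atropisomerism, so the problems are regiochemical and entropic only. The sensitive groups are the three phenols: ring B is an aryloxy-resorcinol that oxidises easily in base and air, so the phenols are best carried as methyl ethers until the last step. Three things make the synthesis hard: B1 is crowded between the B2 oxygen and the chain carbon B6, a 20-membered ring has to be closed, and once the ether bond is removed both rings become the same 5-alkylresorcinol, so a hidden twofold symmetry must be broken at some point. The plan rests on that same feature. A carboxyl placed on A4 and on B5 turns each ring into a 6-alkyl-2,4-dihydroxybenzoate, the aromatic form of a folded tetraketide. The carbon skeleton is therefore a head-to-head pair of tetraketides grown from the two ends of hexadecanedioic acid 1, whose carboxyl carbons become A5 and B6.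

**Retrosynthetic reasoning**

The three phenols of 19 are masked as methyl ethers, which leads back to 18. The forward step is a Lewis-acid ether cleavage that leaves the diaryl ether untouched, because only the methyl carbons can be attacked.

The macrocycle 18 is opened at the B1–O bond, with the oxygen staying on ring A, to the iodophenol 17. This is the only bond whose removal returns two 5-alkylresorcinol rings. A dehydrogenative coupling of the free tetraphenol 12 would be the shortest finish. However, an unblocked resorcinol pair offers nothing to steer a phenoxyl radical towards O–C coupling at B1 rather than C–C coupling, quinone formation or oligomerisation. The bond is therefore planned as a polar, copper-catalysed intramolecular Ullmann etherification. The polarity chosen uses a native resorcinol oxygen of ring A as the nucleophile and puts the leaving group on B1, the most nucleophilic carbon of a resorcinol dimethyl ether, where an electrophile goes by itself.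

The iodophenol 17 is traced through the acetate 16 and the iodine-free acetate 15 to the mono-phenol 14, and then to the symmetrical tetramethyl ether 13. In the forward direction one methyl group is removed from 13. That single event defines ring A. Its phenol is then acylated so that ring A is less nucleophilic than the doubly methoxy-activated ring B during iodination. Because the two rings of 13 are identical and far apart, this is the point where the symmetry is broken.

The tetramethyl ether 13 comes from the tetraphenol 12 by O-methylation, and 12 from the bis-resorcylate 10 by putting back the carboxyl carbons (forward: hydrolysis and double decarboxylation). Once the carboxyls are gone and both oxygens of a ring carry the same group, the two positions ortho to the chain are equivalent. The labels of ring A and ring B therefore take effect only at 14.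

The key disconnection cuts the A4–A5 and B5–B6 bonds of 10 and unfolds both arenes into the open-chain bis(diketo-dioxinone) 8. Cutting here, and not at a chain bond, turns two aromatic rings into one linear chain of carbonyl groups, and both rings can then be formed in one operation. The forward reaction must close each ring by aldol addition of the dioxinone ring carbon to the chain ketone and then dehydrate, without touching the masked carboxyl.

Compound 8 is cut at the two bonds between each former amide carbonyl and the terminal carbon of the keto-dioxinone. This gives two molecules of 6 (used as its dianion 7) and the bis(N-methoxy-N-methylamide) 3. The amide is chosen because its tetrahedral adduct survives until work-up, so each end is acylated once.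

The diamide 3 comes from the diacid 1 through the diacid chloride 2. The keto-dioxinone 6 comes from the trimethyl-dioxinone 4 by acylation of its dienolate 5.

**Alternatives that were turned down**

Alternative 1: The macrocycle is opened in the middle of the chain, at C8'–C9', after the chain has been redrawn as a (Z,Z)-diene 1,3-diyne. The diaryl ether is kept and made early from two monocyclic arenes. In the forward direction the acyclic diaryl ether bis(enyne) A2, with a hex-1-en-5-ynyl arm on A5 and an oct-1-en-7-ynyl arm on B6, would be cyclised by Eglinton coupling (a divalent copper carboxylate in an amine solvent, high dilution) to the tri-O-methyl diene-diyne macrocycle A1. Exhaustive hydrogenation and ether cleavage would follow.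
- For it: the crowded B1–O bond is made between small, fully differentiated arenes, so there is no hidden symmetry to break and no statistical step. Oxidative alkyne dimerisation is also a dependable way to close large rings.
- Against it: the bond formed lies in a featureless run of methylenes, and nothing in 19 points to it. Four unsaturations and two olefin geometries are installed only to be hydrogenated. Both arenes must be made separately with their oxygen patterns, and each needs its own olefination.
- Comparison: this alternative is stronger on the regiochemical certainty of the ether and probably on the ring closure. The chosen strategy offers step economy in the skeleton instead: both rings and the whole chain arise from a C16 diacid and a C4 dioxinone in four steps.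

Alternative 2: Only the crowded edge of ring B is addressed. The B6–C1' bond and the B1 oxygen are traced to an aryne. The aryne released by fluoride from the ortho-silyl aryl triflate A4 would insert into the C2–C3 bond of methyl acetoacetate A5. This acyl-alkylation would give the arylacetic ester A3, with the CH2CO2Me arm on B6 and an acetyl group on B1. A later Baeyer–Villiger oxidation would turn the acetyl group into the B1 oxygen.
- For it: the methoxy group next to the aryne bond polarises it, so the carbon nucleophile adds at the far carbon and the acyl group ends up beside the methoxy group. The contiguous B6/B1/B2 pattern is thus set without ambiguity, and the B1 oxygen arrives distinct from those on B2 and B4.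
- Against it: the step closes no ring and supplies only two of the fourteen chain carbons. Twelve chain carbons, ring A, the ether and the macrocycle all remain. A4 itself needs several steps, and the B1 phenol that emerges is flanked on both sides.
- Comparison: this alternative is stronger on site definition in ring B and needs no statistical step. The chosen strategy is far more convergent, since its key step delivers the complete carbon framework and both rings.

Alternative 3: Ring B is built from a four-membered ring. Thermolysis of the cyclobutenone A7 (an alkenyllithium adduct of a semisquaric ester) would open it to a dienylketene. Six-electron electrocyclisation of the ketene would form the B4–B5 bond and, after tautomerisation, give the hydroquinone A6. In A6 ring B carries OH on B1, isopropoxy on B2, OH on B4 and the chain on B6, and the far end of the chain carries a 3-chloro-5-methoxyphenyl group as ring A.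
- For it: all three oxygens of ring B and the chain position follow from the connectivity of the cyclobutenone. The route is unsymmetrical throughout, and ring A already carries a leaving group on A1.
- Against it: only one ring is built, and ring A is bought. The alkenyl partner is a 2-metallated 1-alkene at the end of a long chain, which needs its own linear synthesis. The B1 and B4 hydroxyls must be told apart, and the hydroquinone is air-sensitive. The final etherification would join a doubly ortho-substituted phenol to an unactivated aryl chloride within a macrocyclisation.
- Comparison: this alternative is stronger on the oxygen pattern of ring B and avoids a statistical step. The chosen strategy answers with a much shorter assembly of the skeleton and an aryl iodide for the ring closure.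

Key step: step 4

Assumption: in the symmetrical intermediates the two rings, fourteen methylene groups apart, react independently. Step 7 is therefore planned as a statistical mono-demethylation, with recovered 13 and over-demethylated material returned to the route.

**Route**

Step 1
Reactants: 1 hexadecanedioic acid
Product: 3 N1,N16-dimethoxy-N1,N16-dimethylhexadecanediamide, via hexadecanedioyl dichloride 2 (not isolated)
Conditions: (COCl)2 (2.5 equiv), DMF (cat.), CH2Cl2, 0 °C to rt; then MeNH(OMe)·HCl (2.5 equiv), Et3N (6 equiv), CH2Cl2, 0 °C to rt
Reagents that add atoms: N,O-dimethylhydroxylamine hydrochloride, CNOC.Cl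
Why: Acid chloride formation followed by Schotten–Baumann-type amidation is routine for a saturated diacid; the suspension of 1 should clear as 2 forms, and no other functional group is present.

Step 2
Reactants: 4 2,2,6-trimethyl-4H-1,3-dioxin-4-one
Product: 6 2,2-dimethyl-6-(2-oxopropyl)-4H-1,3-dioxin-4-one, via lithium dienolate 5 (not isolated)
Conditions: LiN(SiMe3)2 (1.0 equiv), THF, −78 °C; then AcCl (0.5 equiv), −78 °C; aq. NH4Cl
Reagents that add atoms: acetyl chloride, CC(Cl)=O
Why: Vinylogous deprotonation of the 6-methyl group gives dienolate 5, which is C-acylated at the exocyclic carbon (crossed Claisen condensation); two equivalents of 5 per acetyl chloride are used because 6 is more acidic than 4 and is deprotonated as it forms.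

Step 3
Reactants: 6 2,2-dimethyl-6-(2-oxopropyl)-4H-1,3-dioxin-4-one; 3 N1,N16-dimethoxy-N1,N16-dimethylhexadecanediamide
Product: 8 1,22-bis(2,2-dimethyl-4-oxo-4H-1,3-dioxin-6-yl)docosane-2,4,19,21-tetraone, via dilithium dianion 7 (not isolated)
Conditions: 6 (3.0 equiv), LiN(iPr)2 (6.2 equiv), THF, −78 to −40 °C; then 3 (1.0 equiv) in THF, −78 to −20 °C; aq. NH4Cl/1 M HCl to pH 3, 0 °C; used promptly
Reagents that add atoms: none
Why: Dianion 7 reacts at its last-formed, terminal carbanion (Claisen-type C-acylation of a 1,3-dicarbonyl dianion), and the chelated tetrahedral adduct of the N-methoxy-N-methylamide holds each end at the mono-acylation stage until the acidic quench. The two amide groups are remote and should react independently.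

Step 4
Reactants: 8 1,22-bis(2,2-dimethyl-4-oxo-4H-1,3-dioxin-6-yl)docosane-2,4,19,21-tetraone
Product: 10 5,5'-(tetradecane-1,14-diyl)bis(7-hydroxy-2,2-dimethyl-4H-benzo[d][1,3]dioxin-4-one), via bis-aldol adduct 9 (not isolated)
Conditions: Et3N (4 equiv), CH2Cl2, 4 Å molecular sieves, rt
Reagents that add atoms: none
Why: Et3N removes a proton from the methylene between the dioxinone and the first ketone at each chain end, giving a cross-conjugated dienolate whose nucleophilic site is the dioxinone ring carbon next to the lactone carbonyl. That carbon adds to the distal ketone, the one carrying the polymethylene chain, forming the A4–A5 bond at one end and the B5–B6 bond at the other; each ring closes in a 6-(enolexo)-exo-trig aldol mode to give the bis-aldol adduct 9. Loss of water from the tertiary carbinol by an E1cB pathway and enolisation of the remaining ring ketone then give the arene, and the gain of aromatic stabilisation makes the sequence irreversible. The closest known reaction type is the amine-mediated cycloaromatisation of 6-(2,4-dioxoalkyl)dioxinones to isopropylidene-protected 6-alkyl-β-resorcylates, the laboratory counterpart of polyketide aldol folding; here it must run at two remote, non-interacting termini of one molecule. The carbinol and ring-fusion centres of 9 form without control and are all destroyed on aromatisation, so no stereocentre has to be set. The step needs chemoselectivity for C-aldol closure onto the chain ketone over Claisen closure onto the carboxyl carbon and over lactonisation to a pyranone. The substrate secures this because the carboxyl carbon is locked in the dioxinone ring, trans to the side chain across the ring double bond, and is a weakly electrophilic vinylogous carbonate; neither the methylene between the ketones nor an enol oxygen can reach it, whereas the ring carbon and the distal ketone are exactly placed for a six-membered closure.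

Step 5
Reactants: 10 5,5'-(tetradecane-1,14-diyl)bis(7-hydroxy-2,2-dimethyl-4H-benzo[d][1,3]dioxin-4-one)
Product: 12 5,5'-(tetradecane-1,14-diyl)bis(benzene-1,3-diol), via bis(resorcylic acid) 11 (not isolated)
Conditions: KOH (12 equiv), H2O/EtOH, reflux, Ar; then 6 M HCl to pH 1, 90 °C
Reagents that add atoms: none
Why: Saponification opens each isopropylidene salicylate with release of acetone, and the resulting 2,4-dihydroxy-6-alkylbenzoic acid should decarboxylate readily by ipso-protonation, because the carboxyl sits ortho and para to hydroxyl groups (protodecarboxylation of a β-resorcylic acid). Air is excluded because resorcinols oxidise in hot alkali.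

Step 6
Reactants: 12 5,5'-(tetradecane-1,14-diyl)bis(benzene-1,3-diol)
Product: 13 1,14-bis(3,5-dimethoxyphenyl)tetradecane
Conditions: MeI (6 equiv), K2CO3 (8 equiv), acetone, reflux
Reagents that add atoms: iodomethane, CI
Why: Williamson O-methylation of the four equivalent phenols with a weak base in acetone is standard for 5-alkylresorcinols and should not lead to C-alkylation.

Step 7
Reactants: 13 1,14-bis(3,5-dimethoxyphenyl)tetradecane
Product: 14 3-[14-(3,5-dimethoxyphenyl)tetradecyl]-5-methoxyphenol
Conditions: NaSEt (1.1 equiv), DMF, 130 °C; aq. HCl; chromatography, recovered 13 recycled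
Reagents that add atoms: none
Why: Thiolate SN2 demethylation of an aryl methyl ether stops at one methoxy group per ring, since the aryloxide formed makes the second methoxy group of that ring a poor leaving-group precursor. With about one equivalent of thiolate a separable statistical mixture is expected, and the ring that loses its methyl group becomes ring A.

Step 8
Reactants: 14 3-[14-(3,5-dimethoxyphenyl)tetradecyl]-5-methoxyphenol
Product: 15 3-[14-(3,5-dimethoxyphenyl)tetradecyl]-5-methoxyphenyl acetate
Conditions: Ac2O (1.5 equiv), pyridine, DMAP (cat.), CH2Cl2, rt
Reagents that add atoms: acetic anhydride, CC(=O)OC(C)=O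
Why: Routine O-acetylation; the acetate turns the strongly donating phenol of ring A into a weak donor, so that ring B becomes the more nucleophilic arene for the next step.

Step 9
Reactants: 15 3-[14-(3,5-dimethoxyphenyl)tetradecyl]-5-methoxyphenyl acetate
Product: 16 3-[14-(2-iodo-3,5-dimethoxyphenyl)tetradecyl]-5-methoxyphenyl acetate
Conditions: NIS (1.0 equiv), MeCN/CH2Cl2, 0 °C to rt, dark, no acid
Reagents that add atoms: N-iodosuccinimide, O=C1CCC(=O)N1I
Why: Electrophilic aromatic iodination; without acid activation the reagent should attack only the ring with two cooperating methoxy groups, at the carbon para to one and ortho to the other, which is the position next to the chain (B1, identical with B5 by symmetry). The position between the two methoxy groups is less favoured, and the acetoxy-anisole ring A is far less reactive.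

Step 10
Reactants: 16 3-[14-(2-iodo-3,5-dimethoxyphenyl)tetradecyl]-5-methoxyphenyl acetate
Product: 17 3-[14-(2-iodo-3,5-dimethoxyphenyl)tetradecyl]-5-methoxyphenol
Conditions: K2CO3 (0.2 equiv), MeOH/THF, rt; then AcOH
Reagents that add atoms: none
Why: Base-catalysed methanolysis of an aryl acetate is fast at room temperature and leaves the aryl iodide and the methyl ethers untouched.

Step 11
Reactants: 17 3-[14-(2-iodo-3,5-dimethoxyphenyl)tetradecyl]-5-methoxyphenol
Product: 18 tri-O-methyl ether of 19 (20-membered diaryl ether macrocycle with OMe on A3, B2 and B4)
Conditions: CuI (0.3 equiv), picolinic acid (0.6 equiv), K3PO4 (3 equiv), DMSO, 90 °C, Ar, syringe-pump addition of 17 (final 2 mM)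
Reagents that add atoms: none
Why: Ligand-accelerated intramolecular Ullmann diaryl ether synthesis: the unhindered phenoxide of ring A is arylated at B1 through a monovalent copper phenoxide, and the picolinate ligand is suited to aryl iodides with two ortho substituents. Slow addition keeps the substrate dilute and the catalyst-to-substrate ratio high, and the 20-membered ring with its flexible chain should close without strain.

Step 12
Reactants: 18 tri-O-methyl ether of 19
Product: 19 target macrocycle CNP0173380.0 (ring A: 1-aryloxy, 3-hydroxy, 5-alkyl; ring B: 1-aryloxy, 2,4-dihydroxy, 6-alkyl; (CH2)14 bridge from A5 to B6)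
Conditions: BBr3 (6 equiv), CH2Cl2, −78 °C to rt; then H2O, 0 °C; work-up under Ar
Reagents that add atoms: none
Why: Lewis-acid cleavage of the three aryl methyl ethers proceeds by bromide attack at the methyl carbons; the diaryl ether has no sp3 carbon on oxygen and should survive, and the alkane chain is inert.

**Compound list**

1 | hexadecanedioic acid | OC(=O)CCCCCCCCCCCCCCC(=O)O | starting material
2 | hexadecanedioyl dichloride | ClC(=O)CCCCCCCCCCCCCCC(Cl)=O | intermediate
3 | N1,N16-dimethoxy-N1,N16-dimethylhexadecanediamide | CON(C)C(=O)CCCCCCCCCCCCCCC(=O)N(C)OC | intermediate
4 | 2,2,6-trimethyl-4H-1,3-dioxin-4-one | CC1=CC(=O)OC(C)(C)O1 | starting material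
5 | lithium 2,2-dimethyl-6-methylidene-6H-1,3-dioxin-4-olate (lithium dienolate of 4) | C=C1C=C([O-])OC(C)(C)O1.[Li+] | intermediate
6 | 2,2-dimethyl-6-(2-oxopropyl)-4H-1,3-dioxin-4-one | CC(=O)CC1=CC(=O)OC(C)(C)O1 | intermediate
7 | dilithium dianion of 6 (carbanions at the terminal methyl carbon and at the methylene next to the ring) | [Li+].[Li+].[CH2-]C(=O)[CH-]C1=CC(=O)OC(C)(C)O1 | intermediate
8 | 1,22-bis(2,2-dimethyl-4-oxo-4H-1,3-dioxin-6-yl)docosane-2,4,19,21-tetraone | CC1(C)OC(=O)C=C(CC(=O)CC(=O)CCCCCCCCCCCCCCC(=O)CC(=O)CC2=CC(=O)OC(C)(C)O2)O1 | intermediate
9 | bis-aldol adduct: 5,5'-(tetradecane-1,14-diyl)bis(5-hydroxy-2,2-dimethyl-4a,5,6,7-tetrahydro-4H-benzo[d][1,3]dioxine-4,7-dione), mixture of diastereomers, all four centres transient | O=C1OC(C)(C)OC2=CC(=O)CC(O)(CCCCCCCCCCCCCCC3(O)CC(=O)C=C4OC(C)(C)OC(=O)C34)C12 | intermediate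
10 | 5,5'-(tetradecane-1,14-diyl)bis(7-hydroxy-2,2-dimethyl-4H-benzo[d][1,3]dioxin-4-one) | O=C1OC(C)(C)Oc2cc(O)cc(CCCCCCCCCCCCCCc3cc(O)cc4OC(C)(C)OC(=O)c34)c12 | intermediate
11 | 6,6'-(tetradecane-1,14-diyl)bis(2,4-dihydroxybenzoic acid) | OC(=O)c1c(O)cc(O)cc1CCCCCCCCCCCCCCc1cc(O)cc(O)c1C(O)=O | intermediate
12 | 5,5'-(tetradecane-1,14-diyl)bis(benzene-1,3-diol) | Oc1cc(O)cc(c1)CCCCCCCCCCCCCCc1cc(O)cc(O)c1 | intermediate
13 | 1,14-bis(3,5-dimethoxyphenyl)tetradecane | COc1cc(OC)cc(c1)CCCCCCCCCCCCCCc1cc(OC)cc(OC)c1 | intermediate
14 | 3-[14-(3,5-dimethoxyphenyl)tetradecyl]-5-methoxyphenol | COc1cc(O)cc(c1)CCCCCCCCCCCCCCc1cc(OC)cc(OC)c1 | intermediate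
15 | 3-[14-(3,5-dimethoxyphenyl)tetradecyl]-5-methoxyphenyl acetate | COc1cc(OC(C)=O)cc(c1)CCCCCCCCCCCCCCc1cc(OC)cc(OC)c1 | intermediate
16 | 3-[14-(2-iodo-3,5-dimethoxyphenyl)tetradecyl]-5-methoxyphenyl acetate | COc1cc(OC(C)=O)cc(c1)CCCCCCCCCCCCCCc1cc(OC)cc(OC)c1I | intermediate
17 | 3-[14-(2-iodo-3,5-dimethoxyphenyl)tetradecyl]-5-methoxyphenol | COc1cc(O)cc(c1)CCCCCCCCCCCCCCc1cc(OC)cc(OC)c1I | intermediate
18 | tri-O-methyl ether of 19 (OMe on A3, B2 and B4; ether O between A1 and B1; (CH2)14 from A5 to B6) | COc1cc2cc(c1)Oc1c(OC)cc(OC)cc1CCCCCCCCCCCCCC2 | intermediate
19 | target macrocycle CNP0173380.0 (no stereocentre) | Oc1cc2cc(c1)Oc1c(O)cc(O)cc1CCCCCCCCCCCCCC2 | target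

**Step count and least certain steps**

Total step count: 12. Longest linear sequence: 11 steps (1 to 19 through steps 1 and 3 to 12); step 2 is a one-step branch from 4.

Step 4 (key step). The most likely failure is incomplete folding at one of the two termini: stalling at the aldol or mono-aromatised stage, or base-induced retro-Claisen cleavage of a 1,3-diketone that outruns a slow aldol. Either halves or destroys the skeleton. The fallback changes the folding substrate from the masked to the free triketo ester and sets out from 8. Heating 8 with methanol in toluene (sealed, 110 °C) should expel acetone from each dioxinone by a retro-[4+2] reaction and trap the ketene functions to give dimethyl 3,5,7,22,24,26-hexaoxooctacosanedioate F1. Mild carbonate base in methanol followed by HCl/MeOH should fold F1 in the aldol mode to dimethyl 6,6'-(tetradecane-1,14-diyl)bis(2,4-dihydroxybenzoate) F2. Here the geometric protection against Claisen and pyranone closure is lost, and selectivity rests on the mild base. Saponification and decarboxylation of F2 under the conditions of step 5 bring the route back at 12.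

Step 3. The double acylation may stop after one end. Compound 3 may be poorly soluble at low temperature, and any mono-adduct consumes the precious dianion. The tetraketone may also begin to aromatise or decompose on work-up. The fallback replaces the hard dianion by a soft magnesium enolate; it sets out from 5 and 2 and returns at 8. Acylation of the dienolate 5 with monoallyl malonate activated as its imidazolide should give allyl 4-(2,2-dimethyl-4-oxo-4H-1,3-dioxin-6-yl)-3-oxobutanoate F3. Treatment of F3 with MgCl2 and pyridine and then with the diacid chloride 2 should C-acylate the malonate-type carbon at both ends and give diallyl 2,19-bis[(2,2-dimethyl-4-oxo-4H-1,3-dioxin-6-yl)acetyl]-3,18-dioxoicosanedioate F4. Pd(PPh3)4 (zerovalent palladium) with morpholine should then remove the allyl groups with decarboxylation and deliver 8.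

Step 7. Because the rings react independently, demethylation of the second ring competes with the first throughout, and conversion at 130 °C is hard to stop at the mono-phenol. A mixture is unavoidable, and the risk is a poor return of 14 per pass. The fallback approaches 14 from the other side and sets out from 13. Excess NaSEt should drive both rings cleanly to the mono-demethylated stage and give 5,5'-(tetradecane-1,14-diyl)bis(3-methoxyphenol) F5. One equivalent of MeI with K2CO3 at room temperature should then mono-methylate F5 to 14, where the route is rejoined. That alkylation can be dosed and followed, and recovered F5 and over-methylated 13 both re-enter. The event stays statistical.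

Step 9. Iodination may not be confined to ring B: competing attack on the acetoxy-anisole ring A, or a second iodination of ring B at the other position ortho to the chain, would consume material once the reagent is no longer limiting. The fallback switches ring A off electronically instead of relying on a rate difference; it sets out from 14 and returns at 17. MsCl and Et3N should give 3-[14-(3,5-dimethoxyphenyl)tetradecyl]-5-methoxyphenyl methanesulfonate F6, whose sulfonate-bearing ring is deactivated. Iodination of F6, if need be with acid activation of NIS, should give 3-[14-(2-iodo-3,5-dimethoxyphenyl)tetradecyl]-5-methoxyphenyl methanesulfonate F7. Hot KOH in aqueous methanol should then cleave the aryl sulfonate and give 17.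

Step 11. Intermolecular etherification to oligomers may outrun the entropically costly 20-membered closure, and slow activation of the electron-rich, doubly ortho-substituted C–I bond may lead to protodeiodination. The fallback reverses the polarity of the ether formation so that the electrophile is unhindered; it sets out from 14 and returns at 18. Tf2O and pyridine should give 3-[14-(3,5-dimethoxyphenyl)tetradecyl]-5-methoxyphenyl trifluoromethanesulfonate F8. Vilsmeier–Haack formylation (POCl3, DMF) should attack only ring B at the carbon next to the chain and give 3-[14-(2-formyl-3,5-dimethoxyphenyl)tetradecyl]-5-methoxyphenyl trifluoromethanesulfonate F9. Dakin oxidation (mCPBA, then Et3N/MeOH) should convert the formyl group into the B1 hydroxyl and give 3-[14-(2-hydroxy-3,5-dimethoxyphenyl)tetradecyl]-5-methoxyphenyl trifluoromethanesulfonate F10. A Buchwald–Hartwig-type C–O coupling under high dilution (Pd(OAc)2, tBuXPhos, K3PO4, toluene, 100 °C) should then join the B1 oxygen to A1 with loss of triflate and give 18. Here the ether oxygen comes from ring B and the original A1 oxygen leaves as triflate. The demanding element is the doubly ortho-substituted phenol nucleophile.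

**Further compounds**

F1 | step 4 | dimethyl 3,5,7,22,24,26-hexaoxooctacosanedioate | COC(=O)CC(=O)CC(=O)CC(=O)CCCCCCCCCCCCCCC(=O)CC(=O)CC(=O)CC(=O)OC
F2 | step 4 | dimethyl 6,6'-(tetradecane-1,14-diyl)bis(2,4-dihydroxybenzoate) | COC(=O)c1c(O)cc(O)cc1CCCCCCCCCCCCCCc1cc(O)cc(O)c1C(=O)OC
F3 | step 3 | allyl 4-(2,2-dimethyl-4-oxo-4H-1,3-dioxin-6-yl)-3-oxobutanoate | C=CCOC(=O)CC(=O)CC1=CC(=O)OC(C)(C)O1
F4 | step 3 | diallyl 2,19-bis[(2,2-dimethyl-4-oxo-4H-1,3-dioxin-6-yl)acetyl]-3,18-dioxoicosanedioate (methine centres enolised, no defined configuration) | C=CCOC(=O)C(C(=O)CC1=CC(=O)OC(C)(C)O1)C(=O)CCCCCCCCCCCCCCC(=O)C(C(=O)OCC=C)C(=O)CC1=CC(=O)OC(C)(C)O1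
F5 | step 7 | 5,5'-(tetradecane-1,14-diyl)bis(3-methoxyphenol) | COc1cc(O)cc(c1)CCCCCCCCCCCCCCc1cc(O)cc(OC)c1
F6 | step 9 | 3-[14-(3,5-dimethoxyphenyl)tetradecyl]-5-methoxyphenyl methanesulfonate | COc1cc(OS(C)(=O)=O)cc(c1)CCCCCCCCCCCCCCc1cc(OC)cc(OC)c1
F7 | step 9 | 3-[14-(2-iodo-3,5-dimethoxyphenyl)tetradecyl]-5-methoxyphenyl methanesulfonate | COc1cc(OS(C)(=O)=O)cc(c1)CCCCCCCCCCCCCCc1cc(OC)cc(OC)c1I
F8 | step 11 | 3-[14-(3,5-dimethoxyphenyl)tetradecyl]-5-methoxyphenyl trifluoromethanesulfonate | COc1cc(OS(=O)(=O)C(F)(F)F)cc(c1)CCCCCCCCCCCCCCc1cc(OC)cc(OC)c1
F9 | step 11 | 3-[14-(2-formyl-3,5-dimethoxyphenyl)tetradecyl]-5-methoxyphenyl trifluoromethanesulfonate | COc1cc(OS(=O)(=O)C(F)(F)F)cc(c1)CCCCCCCCCCCCCCc1cc(OC)cc(OC)c1C=O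
F10 | step 11 | 3-[14-(2-hydroxy-3,5-dimethoxyphenyl)tetradecyl]-5-methoxyphenyl trifluoromethanesulfonate | COc1cc(OS(=O)(=O)C(F)(F)F)cc(c1)CCCCCCCCCCCCCCc1cc(OC)cc(OC)c1O
A1 | alternative 1 | tri-O-methyl macrocyclic (Z,Z)-diene 1,3-diyne | COc1cc(OC)c2Oc3cc(OC)cc(c3)/C=C\CCC#CC#CCCCC/C=C\c2c1
A2 | alternative 1 | 1-[3-((Z)-hex-1-en-5-yn-1-yl)-5-methoxyphenoxy]-2,4-dimethoxy-6-((Z)-oct-1-en-7-yn-1-yl)benzene | COc1cc(OC)c(Oc2cc(OC)cc(/C=C\CCC#C)c2)c(/C=C\CCCCC#C)c1
A3 | alternative 2 | methyl 2-(2-acetyl-3,5-dimethoxyphenyl)acetate | COC(=O)Cc1cc(OC)cc(OC)c1C(C)=O
A4 | alternative 2 | 3,5-dimethoxy-2-(trimethylsilyl)phenyl trifluoromethanesulfonate | COc1cc(OC)c([Si](C)(C)C)c(OS(=O)(=O)C(F)(F)F)c1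
A5 | alternative 2 | methyl acetoacetate | COC(=O)CC(C)=O
A6 | alternative 3 | 2-[14-(3-chloro-5-methoxyphenyl)tetradecyl]-6-isopropoxybenzene-1,4-diol | Oc1c(OC(C)C)cc(O)cc1CCCCCCCCCCCCCCc1cc(Cl)cc(OC)c1
A7 | alternative 3 | 4-[16-(3-chloro-5-methoxyphenyl)hexadec-1-en-2-yl]-4-hydroxy-3-isopropoxycyclobut-2-en-1-one (racemic) | O=C1C=C(OC(C)C)C1(O)C(=C)CCCCCCCCCCCCCCc1cc(Cl)cc(OC)c1
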